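**Plan**
Retrosynthesis: the interflavan bond C4(upper unit)–C6(lower unit) is cut first (Friedel–Crafts alkylation), then in each flavan unit the two ring C bonds O1–C8a and C3–C4, leading back to 3,4-bis(benzyloxy)-2-fluorobenzoyl chloride (ring A plus C4) and an α-benzyloxy aryl ketone (ring B, C2, C3, O1).
Forward: the ring A acid chloride is made in three steps and each ketone in one; a single annulation then closes ring C as a flat 3-benzyloxychromen-4-one, and the same event is run a second time for the upper unit.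
Enabling feature: O1 and C4 are the ortho substituents on C8a and C4a of ring A, so at the C4 carbonyl level the aroyl group is both the electrophile for C3 and the activator of the ortho C8a–F bond, while O1–C2–C3 at the ketone level is an ambident enolate that reacts first at C3 and then at O1.
Stereochemistry: C2, C3 and C4 of each unit come from an enantioselective all-syn hydrogenation of the flat pyranone ring (all-cis, 2R,3R,4R); C4 of the upper unit is set again in the coupling, where the lower unit enters anti to the 3-benzyloxy group (4β, 3,4-trans).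
End game: a benzyl carbonate on O4 keeps C4 of the lower unit from ionising, the upper unit is activated as its trichloroacetimidate, and one hydrogenolysis frees all ten hydroxyl groups.

Key step: step 5

Remark: flavan numbering is used for each unit (O1, C2, C3, C4, C4a, C5 to C8, C8a; ring A benzo, ring B 2-aryl, ring C pyran); the target is read from its SMILES as epioritin-(4β→6)-epimesquitol-4α-ol, upper unit 2,3-cis-3,4-trans (2R,3R,4S) and lower unit all-cis (2R,3R,4R); compounds 1, 6, 7, 14 and benzyl bromide are taken to be catalogue materials.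

Step 1
Reactants: 1 3-fluorobenzene-1,2-diol
Product: 2 1,2-bis(benzyloxy)-3-fluorobenzene
Conditions: BnBr (2.2 equiv), K2CO3, DMF, 60 °C
Reagents that add atoms: benzyl bromide, BrCc1ccccc1
Why: Williamson ether synthesis, in which both phenoxides are alkylated by SN2 at the benzylic carbon.

Step 2
Reactants: 2 1,2-bis(benzyloxy)-3-fluorobenzene
Product: 4 3,4-bis(benzyloxy)-2-fluorobenzoic acid, via [3,4-bis(benzyloxy)-2-fluorophenyl]lithium 3 (not isolated)
Conditions: n-BuLi (1.1 equiv), THF, −78 °C; CO2 (gas), −78 → 0 °C; 1 M HCl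
Reagents that add atoms: carbon dioxide, O=C=O
Why: Fluorine-directed ortho-lithiation followed by carboxylation: the ring hydrogen next to fluorine is the most acidic one, and at −78 °C its removal should outpace benzylic deprotonation.

Step 3
Reactants: 4 3,4-bis(benzyloxy)-2-fluorobenzoic acid
Product: 5 3,4-bis(benzyloxy)-2-fluorobenzoyl chloride
Conditions: (COCl)2 (1.5 equiv), DMF (cat.), CH2Cl2, 0 → 23 °C; evaporated and used crude
Reagents that add atoms: oxalyl chloride, O=C(Cl)C(=O)Cl
Why: Acid chloride formation through the chloroiminium salt generated from DMF, under conditions that leave benzyl ethers and the aryl fluoride untouched.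

Step 4
Reactants: 6 1,2-bis(benzyloxy)-4-bromobenzene; 7 2-(benzyloxy)-N-methoxy-N-methylacetamide
Product: 9 2-(benzyloxy)-1-[3,4-bis(benzyloxy)phenyl]ethan-1-one, via [3,4-bis(benzyloxy)phenyl]lithium 8 (not isolated)
Conditions: n-BuLi (1.05 equiv), THF, −78 °C; 7, −78 → 0 °C; 1 M HCl
Reagents that add atoms: none
Why: Bromine–lithium exchange followed by the Weinreb ketone synthesis, in which the chelated tetrahedral adduct holds until work-up and so prevents a second addition.

Step 5
Reactants: 9 2-(benzyloxy)-1-[3,4-bis(benzyloxy)phenyl]ethan-1-one; 5 3,4-bis(benzyloxy)-2-fluorobenzoyl chloride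
Product: 11 3,7,8-tris(benzyloxy)-2-[3,4-bis(benzyloxy)phenyl]-4H-chromen-4-one, via fluoro-1,3-diketone 10 (not isolated)
Conditions: LiN(SiMe3)2 (2.2 equiv), THF, −78 °C; 5, −78 → 0 °C; then DMF, 100 °C
Reagents that add atoms: none
Why: The lithium enolate of 9 (O1–C2=C3) is acylated at C3 by acid chloride 5 (Claisen-type C-acylation, forms C3–C4) and the more acidic diketone 10 is at once deprotonated by the second equivalent of base; on heating in DMF the enolate oxygen O1 adds to C8a, ortho to the aroyl group, and fluoride leaves (addition–elimination, SNAr), which forms O1–C8a and the 4-pyranone ring C. The closest known reaction type is the one-pot C-acylation and intramolecular SNAr cyclisation of ketone enolates with 2-fluorobenzoyl chlorides that gives flavones, chromones and 4-quinolones. Ring C closes in a 6-exo-trig mode at the aromatic carbon C8a, the anionic σ-adduct being stabilised by the C4 carbonyl on C4a. No stereocentre is formed here; the step delivers C2, C3 and C4 as a flat enone whose two faces are distinguished in step 6. The step needs C- over O-acylation and O- over C-arylation: the first is secured because any enol ester is transacylated by enolate to the doubly stabilised diketonate, the second because only O1 can reach C8a through a six-membered transition state and the single fluorine of ring A sits at C8a; since that fluorine is activated only by the ortho acyl group, heating in a dipolar aprotic solvent is planned.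

Step 6
Reactants: 11 3,7,8-tris(benzyloxy)-2-[3,4-bis(benzyloxy)phenyl]-4H-chromen-4-one
Product: 12 (2R,3R,4R)-3,7,8-tris(benzyloxy)-2-[3,4-bis(benzyloxy)phenyl]-3,4-dihydro-2H-chromen-4-ol
Conditions: H2 (100 bar), Ru(cod)(2-methylallyl)2 (5 mol %), SINpEt·HBF4 [1,3-bis(1-(naphthalen-1-yl)ethyl)-4,5-dihydroimidazolium tetrafluoroborate, the (R,R) or (S,S) antipode that gives the 2R series, 10 mol %], KOtBu (15 mol %), toluene, 25 °C
Reagents that add atoms: none
Why: Proposed new method: a chiral Ru–NHC hydride formed from Ru(cod)(2-methylallyl)2 and the imidazolinium salt should add H2 syn across the C2=C3 bond of the vinylogous ester from the enantioface selected by the ligand and then reduce the C4 ketone of the resulting cis-3-benzyloxyflavanone from the same open face, anti to the pseudo-axial 3-benzyloxy group, so that all hydrogens enter from one face and C2, C3 and C4 are set all-cis as 2R,3R,4R; the closest known reaction types are the enantioselective Ru–NHC hydrogenation of flavones and chromones to cis-flavan-4-ols and the all-syn hydrogenation of 3-alkoxyflavones over heterogeneous catalysts, neither of which covers an enantioenriched 2,3,4-triad from a 3-alkoxyflavone.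

Step 7
Reactants: 12 (2R,3R,4R)-3,7,8-tris(benzyloxy)-2-[3,4-bis(benzyloxy)phenyl]-3,4-dihydro-2H-chromen-4-ol
Product: 13 benzyl (2R,3S,4R)-3,7,8-tris(benzyloxy)-2-[3,4-bis(benzyloxy)phenyl]-3,4-dihydro-2H-chromen-4-yl carbonate
Conditions: LiN(SiMe3)2 (1.1 equiv), THF, −78 °C; benzyl chloroformate, −78 → 0 °C
Reagents that add atoms: benzyl chloroformate, O=C(Cl)OCc1ccccc1
Why: Acylation of the lithium alkoxide at O4 (carbonate formation, C4–O bond untouched, the change of the C3 descriptor being formal only) masks O4 as a nucleophile, makes C4 of the lower unit much slower to ionise than the imidate of the upper unit, and is removed later on its benzyl side together with the benzyl ethers.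

Step 8
Reactants: 14 1-(benzyloxy)-4-bromobenzene; 7 2-(benzyloxy)-N-methoxy-N-methylacetamide
Product: 16 2-(benzyloxy)-1-[4-(benzyloxy)phenyl]ethan-1-one, via [4-(benzyloxy)phenyl]lithium 15 (not isolated)
Conditions: n-BuLi (1.05 equiv), THF, −78 °C; 7, −78 → 0 °C; 1 M HCl
Reagents that add atoms: none
Why: Bromine–lithium exchange and Weinreb ketone synthesis, as in step 4.

Step 9
Reactants: 16 2-(benzyloxy)-1-[4-(benzyloxy)phenyl]ethan-1-one; 5 3,4-bis(benzyloxy)-2-fluorobenzoyl chloride
Product: 18 3,7,8-tris(benzyloxy)-2-[4-(benzyloxy)phenyl]-4H-chromen-4-one, via fluoro-1,3-diketone 17 (not isolated)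
Conditions: LiN(SiMe3)2 (2.2 equiv), THF, −78 °C; 5, −78 → 0 °C; then DMF, 100 °C
Reagents that add atoms: none
Why: The same Claisen-type C-acylation and intramolecular SNAr sequence as in step 5 builds ring C of the upper unit, with C-acylation and closure at C8a secured in the same way.

Step 10
Reactants: 18 3,7,8-tris(benzyloxy)-2-[4-(benzyloxy)phenyl]-4H-chromen-4-one
Product: 19 (2R,3R,4R)-3,7,8-tris(benzyloxy)-2-[4-(benzyloxy)phenyl]-3,4-dihydro-2H-chromen-4-ol
Conditions: H2 (100 bar), Ru(cod)(2-methylallyl)2 (5 mol %), SINpEt·HBF4 (same antipode as in step 6, 10 mol %), KOtBu (15 mol %), toluene, 25 °C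
Reagents that add atoms: none
Why: Proposed new method: as in step 6, syn addition of H2 to C2=C3 from the ligand-selected enantioface followed by reduction of the C4 ketone from the same face, anti to the 3-benzyloxy group, should give the all-cis 2R,3R,4R triad; the closest known reaction type is the enantioselective Ru–NHC hydrogenation of flavones to cis-flavan-4-ols.

Step 11
Reactants: 19 (2R,3R,4R)-3,7,8-tris(benzyloxy)-2-[4-(benzyloxy)phenyl]-3,4-dihydro-2H-chromen-4-ol
Product: 20 (2R,3S,4R)-3,7,8-tris(benzyloxy)-2-[4-(benzyloxy)phenyl]-3,4-dihydro-2H-chromen-4-yl 2,2,2-trichloroacetimidate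
Conditions: Cl3CCN (5 equiv), DBU (0.1 equiv), CH2Cl2, 0 °C; filtered through Et3N-deactivated silica and used at once
Reagents that add atoms: trichloroacetonitrile, N#CC(Cl)(Cl)Cl
Why: Base-catalysed addition of the C4 alkoxide to the nitrile (trichloroacetimidate formation) turns the hydroxyl into a leaving group that ionises with catalytic acid at low temperature, without change at C4 because the C4–O bond is not touched.

Step 12
Reactants: 20 (2R,3S,4R)-3,7,8-tris(benzyloxy)-2-[4-(benzyloxy)phenyl]-3,4-dihydro-2H-chromen-4-yl 2,2,2-trichloroacetimidate; 13 benzyl (2R,3S,4R)-3,7,8-tris(benzyloxy)-2-[3,4-bis(benzyloxy)phenyl]-3,4-dihydro-2H-chromen-4-yl carbonate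
Product: 21 3,7,8,4'-tetra-O-benzylepioritin-(4β→6)-3,7,8,3',4'-penta-O-benzyl-4-O-(benzyloxycarbonyl)epimesquitol-4α-ol
Conditions: 13 (3 equiv), TMSOTf (0.1 equiv), 4 Å molecular sieves, CH2Cl2, −78 → −40 °C, slow addition of 20
Reagents that add atoms: none
Why: Friedel–Crafts alkylation: TMSOTf ionises the imidate to the C4 benzylic cation of the upper unit, stabilised by the para 7-benzyloxy group, and 13 should attack through C6 (ortho to O7 and para to O1, whereas C5 is activated only by the twisted O8 and is blocked by the peri C4 substituent) from the face anti to the 3-benzyloxy and 2-aryl groups, setting the upper C4 as 4β, while the excess of 13 and the slow addition hold back self-condensation of the upper unit.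

Step 13
Reactants: 21 3,7,8,4'-tetra-O-benzylepioritin-(4β→6)-3,7,8,3',4'-penta-O-benzyl-4-O-(benzyloxycarbonyl)epimesquitol-4α-ol
Product: 22 epioritin-(4β→6)-epimesquitol-4α-ol (CNP0275688.2)
Conditions: H2 (1 bar), Pd(OH)2/C, THF/MeOH, 23 °C; filtration and Sephadex LH-20 chromatography under argon
Reagents that add atoms: none
Why: Hydrogenolysis in a neutral solvent cleaves the nine benzyl ethers and the benzyl carbonate at their O–CH2Ph bonds (the carbonic monoester then loses CO2), while the interflavan C–C bond and the lower C4–OH, which ionise only under acid, should remain.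

**Compound list**
1 | 3-fluorobenzene-1,2-diol (3-fluorocatechol) | Oc1cccc(F)c1O | starting material
2 | 1,2-bis(benzyloxy)-3-fluorobenzene | Fc1cccc(OCc2ccccc2)c1OCc1ccccc1 | intermediate
3 | [3,4-bis(benzyloxy)-2-fluorophenyl]lithium (formed in the flask) | [Li]c1ccc(OCc2ccccc2)c(OCc2ccccc2)c1F | intermediate
4 | 3,4-bis(benzyloxy)-2-fluorobenzoic acid | OC(=O)c1ccc(OCc2ccccc2)c(OCc2ccccc2)c1F | intermediate
5 | 3,4-bis(benzyloxy)-2-fluorobenzoyl chloride | O=C(Cl)c1ccc(OCc2ccccc2)c(OCc2ccccc2)c1F | intermediate
6 | 1,2-bis(benzyloxy)-4-bromobenzene | Brc1ccc(OCc2ccccc2)c(OCc2ccccc2)c1 | starting material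
7 | 2-(benzyloxy)-N-methoxy-N-methylacetamide | CON(C)C(=O)COCc1ccccc1 | starting material
8 | [3,4-bis(benzyloxy)phenyl]lithium (formed in the flask) | [Li]c1ccc(OCc2ccccc2)c(OCc2ccccc2)c1 | intermediate
9 | 2-(benzyloxy)-1-[3,4-bis(benzyloxy)phenyl]ethan-1-one | O=C(COCc1ccccc1)c1ccc(OCc2ccccc2)c(OCc2ccccc2)c1 | intermediate
10 | 2-(benzyloxy)-1-[3,4-bis(benzyloxy)-2-fluorophenyl]-3-[3,4-bis(benzyloxy)phenyl]propane-1,3-dione (formed in the flask as its lithium enolate) | O=C(c1ccc(OCc2ccccc2)c(OCc2ccccc2)c1F)C(OCc1ccccc1)C(=O)c1ccc(OCc2ccccc2)c(OCc2ccccc2)c1 | intermediate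
11 | 3,7,8-tris(benzyloxy)-2-[3,4-bis(benzyloxy)phenyl]-4H-chromen-4-one | O=c1c(OCc2ccccc2)c(-c2ccc(OCc3ccccc3)c(OCc3ccccc3)c2)oc2c(OCc3ccccc3)c(OCc3ccccc3)ccc12 | intermediate
12 | (2R,3R,4R)-3,7,8-tris(benzyloxy)-2-[3,4-bis(benzyloxy)phenyl]-3,4-dihydro-2H-chromen-4-ol (2,3-cis-3,4-cis) | c1cc2c(c(OCc3ccccc3)c1OCc1ccccc1)O[C@H](c1ccc(OCc3ccccc3)c(OCc3ccccc3)c1)[C@H](OCc1ccccc1)[C@@H]2O | intermediate
13 | benzyl (2R,3S,4R)-3,7,8-tris(benzyloxy)-2-[3,4-bis(benzyloxy)phenyl]-3,4-dihydro-2H-chromen-4-yl carbonate (all-cis; same spatial arrangement as 12) | c1cc2c(c(OCc3ccccc3)c1OCc1ccccc1)O[C@H](c1ccc(OCc3ccccc3)c(OCc3ccccc3)c1)[C@H](OCc1ccccc1)[C@@H]2OC(=O)OCc1ccccc1 | intermediate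
14 | 1-(benzyloxy)-4-bromobenzene | Brc1ccc(OCc2ccccc2)cc1 | starting material
15 | [4-(benzyloxy)phenyl]lithium (formed in the flask) | [Li]c1ccc(OCc2ccccc2)cc1 | intermediate
16 | 2-(benzyloxy)-1-[4-(benzyloxy)phenyl]ethan-1-one | O=C(COCc1ccccc1)c1ccc(OCc2ccccc2)cc1 | intermediate
17 | 2-(benzyloxy)-1-[3,4-bis(benzyloxy)-2-fluorophenyl]-3-[4-(benzyloxy)phenyl]propane-1,3-dione (formed in the flask as its lithium enolate) | O=C(c1ccc(OCc2ccccc2)c(OCc2ccccc2)c1F)C(OCc1ccccc1)C(=O)c1ccc(OCc2ccccc2)cc1 | intermediate
18 | 3,7,8-tris(benzyloxy)-2-[4-(benzyloxy)phenyl]-4H-chromen-4-one | O=c1c(OCc2ccccc2)c(-c2ccc(OCc3ccccc3)cc2)oc2c(OCc3ccccc3)c(OCc3ccccc3)ccc12 | intermediate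
19 | (2R,3R,4R)-3,7,8-tris(benzyloxy)-2-[4-(benzyloxy)phenyl]-3,4-dihydro-2H-chromen-4-ol (2,3-cis-3,4-cis) | c1cc2c(c(OCc3ccccc3)c1OCc1ccccc1)O[C@H](c1ccc(OCc3ccccc3)cc1)[C@H](OCc1ccccc1)[C@@H]2O | intermediate
20 | (2R,3S,4R)-3,7,8-tris(benzyloxy)-2-[4-(benzyloxy)phenyl]-3,4-dihydro-2H-chromen-4-yl 2,2,2-trichloroacetimidate (all-cis; same spatial arrangement as 19) | c1cc2c(c(OCc3ccccc3)c1OCc1ccccc1)O[C@H](c1ccc(OCc3ccccc3)cc1)[C@H](OCc1ccccc1)[C@@H]2OC(=N)C(Cl)(Cl)Cl | intermediate
21 | 3,7,8,4'-tetra-O-benzylepioritin-(4β→6)-3,7,8,3',4'-penta-O-benzyl-4-O-(benzyloxycarbonyl)epimesquitol-4α-ol (upper 2,3-cis-3,4-trans unit bonded from C4 to C6 of the all-cis lower unit) | c1ccccc1COc1ccc([C@H]2Oc3c(ccc(OCc4ccccc4)c3OCc3ccccc3)[C@H](c3cc4c(c(OCc5ccccc5)c3OCc3ccccc3)O[C@H](c3ccc(OCc5ccccc5)c(OCc5ccccc5)c3)[C@H](OCc3ccccc3)[C@@H]4OC(=O)OCc3ccccc3)[C@H]2OCc2ccccc2)cc1 | intermediate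
22 | epioritin-(4β→6)-epimesquitol-4α-ol (CNP0275688.2): (2R,3R,4S)-3,7,8-trihydroxy-2-(4-hydroxyphenyl)chroman-4-yl unit bonded through C4 to C6 of (2R,3R,4R)-2-(3,4-dihydroxyphenyl)chromane-3,4,7,8-tetrol | Oc1ccc([C@H]2Oc3c(ccc(O)c3O)[C@H](c3cc4c(c(O)c3O)O[C@H](c3ccc(O)c(O)c3)[C@H](O)[C@@H]4O)[C@H]2O)cc1 | target

**Count and risks**
Total step count: 13. Longest linear sequence: 8 steps (1, 2, 3, 5, 6, 7, 12, 13).

Step 6. The chiral catalyst may discriminate poorly between the faces of the tetrasubstituted alkoxy enone. C3 of the intermediate ketone may epimerise under the basic conditions before C4 is reduced. Reduction may also stop at the ketone stage. The fallback sets out from 11 and comes back at 12. Flavone 11 would be hydrogenated without a chiral ligand over PtO2 (H2, 3 bar, EtOAc, 23 °C), the known all-syn reduction of 3-alkoxyflavones, to give the racemic all-cis alcohol F1. The enantiomers would then be separated by preparative chromatography on a chiral stationary phase (amylose tris(3,5-dimethylphenylcarbamate)); the 2R,3R,4R enantiomer is 12.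

Step 10. The same processes threaten the upper unit: weak facial selection, C3 epimerisation before ketone reduction, and incomplete reduction. The fallback sets out from 18 and comes back at 19. Flavone 18 would be hydrogenated over PtO2 (H2, 3 bar, EtOAc, 23 °C) to the racemic all-cis alcohol F2, which would be resolved on the same chiral stationary phase to give 19.

Step 12. The cation of the upper unit may be captured by ring A of another upper unit (oligomerisation). It may lose H3 to give a flav-3-ene. It may attack with poor face selectivity. The carbonate of 13 may ionise under the acid. The fallback sets out from 19 (with 13) and comes back at 21. Alcohol 19 would be treated with phenylmethanethiol and BF3·OEt2 (CH2Cl2, −20 °C), so that the thiol captures the C4 cation anti to the 3-benzyloxy group and gives the 4β-benzylsulfanyl flavan F3, a storable donor. F3 and an excess of 13 would then be treated with AgBF4 (THF, 0 °C), a thiophilic activation known for joining 5-deoxyflavan units under conditions in which oxygen leaving groups stay in place, to give 21.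

**Further compounds**
F1 | step 6 | racemic all-cis 3,7,8-tris(benzyloxy)-2-[3,4-bis(benzyloxy)phenyl]-3,4-dihydro-2H-chromen-4-ol (12 plus its enantiomer) | c1cc2c(c(OCc3ccccc3)c1OCc1ccccc1)O[C@H](c1ccc(OCc3ccccc3)c(OCc3ccccc3)c1)[C@H](OCc1ccccc1)[C@@H]2O.c1cc2c(c(OCc3ccccc3)c1OCc1ccccc1)O[C@@H](c1ccc(OCc3ccccc3)c(OCc3ccccc3)c1)[C@@H](OCc1ccccc1)[C@H]2O
F2 | step 10 | racemic all-cis 3,7,8-tris(benzyloxy)-2-[4-(benzyloxy)phenyl]-3,4-dihydro-2H-chromen-4-ol (19 plus its enantiomer) | c1cc2c(c(OCc3ccccc3)c1OCc1ccccc1)O[C@H](c1ccc(OCc3ccccc3)cc1)[C@H](OCc1ccccc1)[C@@H]2O.c1cc2c(c(OCc3ccccc3)c1OCc1ccccc1)O[C@@H](c1ccc(OCc3ccccc3)cc1)[C@@H](OCc1ccccc1)[C@H]2O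
F3 | step 12 | (2R,3S,4S)-4-(benzylsulfanyl)-3,7,8-tris(benzyloxy)-2-[4-(benzyloxy)phenyl]-3,4-dihydro-2H-chromene (4β-benzylsulfanyl, 2,3-cis-3,4-trans) | c1cc2c(c(OCc3ccccc3)c1OCc1ccccc1)O[C@H](c1ccc(OCc3ccccc3)cc1)[C@H](OCc1ccccc1)[C@H]2SCc1ccccc1
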